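The pitfall I met first in this flask was reading the charged coupling partner as target already earned.

    coupling partner + target → over-reaction product (k1 = 0.095 M⁻¹ h⁻¹)
    starting material + coupling partner → intermediate + released group (k2 = 0.70 M⁻¹ h⁻¹)
    intermediate → target (k3 = 0.15 h⁻¹)
    starting material + protic impurity → quenched substrate (k4 = 1.5 M⁻¹ h⁻¹)
starting material 1.0 M; coupling partner 0.900 equiv; protic impurity 0.0500 M; time 6.0 d
- at 6.0 d, what has stopped the reaction, if anything has (the coupling partner has run out first / all of the starting material has reacted / forward and back rates have come level / it is still moving)
- amount of target at 6.0 d, in percent of the starting material charged

In this flask the protic impurity had a half-life of 0.462 h against starting material, shorter than 6.0 d. So I struck off 0.0500 M of starting material at once, which left 0.950 M, more than the partner charge. That made the coupling partner the limiting reagent.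

Each molecule of intermediate costs one partner, and each over-reaction product costs another partner and destroys one target. With partner and intermediate at zero, target = C − 2·O, where O is the over-reaction product and C, the partner ceiling, is 90.0%. Setting O aside gave my upper bound, C.

For the lower bound I let intermediate turn into target instantly and froze the selectivity factor k1/k2 at 0.136. Integrating over the starting material consumed gave O near 0.115 M, so the floor was 67.1%. The intermediate's half-life, 0.19 d, is longer than the 1.1 h of starting material by coupling with the partner as charged, so target lags and the truth should clear the floor. I committed to the middle, 78.5%.

The forecast said the coupling partner has run out first and 67.5% (64% to 71%), since “each over-reaction event costs one partner and one target”. Its 0.11 M of over-reaction product put it inside my bracket, just above the floor.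

The flask gave the coupling partner has run out first and 76.9%. It held 6.54% over-reaction product, and C − 2·O gives 76.9%. The neighbour flask, charged with 0.540 equiv of partner, has a ceiling of 54.0%. It ended with 0% of its partner, 0% intermediate and 0.936% over-reaction product, so the same reckoning gives 52.1%, and the neighbour flask held 52.1% target.

Its constants are invented.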